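The route rests on cutting both C–O bonds of the peroxide, so that O1 and O2 of the 1,2-dioxane ring come from hydrogen peroxide. The key step exploits the two electrophilic ring carbons that flank the O1–O2 unit: C3, a ketal carbon, and C6, whose C7–C8–O arm (the future acid) is tied back to it as an oxetane. In one operation, ketal exchange forms C3–O2 and the hydroperoxide then opens the oxetane at C6 with inversion. This closes the six-membered ring, sets C6 and, by equilibration, C3, and frees the C8 alcohol. The precursor is an (R)-2-alkyloxetane with a dimethyl ketal two methylenes away and the complete enyne chain.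

Key step: step 8

Remark: atoms are numbered as in the 1,2-dioxane (O1, O2, C3 to C6; C7 and C8 in the acid arm); anhydrous ethereal H2O2 is assumed to be freshly prepared, titrated and never concentrated to dryness, and the volatile compounds 2 and 4 are assumed to be isolated by careful distillation.

Step 1
Reactants: 1 (R)-1,2-epoxy-5-hexene [(2R)-2-(but-3-en-1-yl)oxirane]
Product: 2 (2R)-2-(but-3-en-1-yl)oxetane
Conditions: Me3S(O)I (3 equiv), KOtBu (3 equiv), t-BuOH, 50 °C
Reagents that add atoms: trimethylsulfoxonium iodide, C[S+](C)(C)=O.[I-]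
Why: Ring expansion with dimethylsulfoxonium methylide (Corey–Chaykovsky reagent): the ylide opens the oxirane at its CH2 terminus and the resulting γ-alkoxide displaces dimethyl sulfoxide in a 4-exo-tet closure, so the C–O bond at the stereocentre is never broken and the (R) configuration is carried over.

Step 2
Reactants: 2 (2R)-2-(but-3-en-1-yl)oxetane
Product: 4 3-[(2R)-oxetan-2-yl]propanal, via secondary ozonide 3 (not isolated)
Conditions: O3, CH2Cl2, −78 °C (stopped at first blue tint); then PPh3, −78 °C → rt
Reagents that add atoms: ozone, [O-][O+]=O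
Why: Ozonolysis with reductive work-up (Criegee mechanism) should cleave the only alkene to the aldehyde, the oxetane ether being inert to ozone at −78 °C and the stereocentre remote from the reacting site.

Step 3
Reactants: 5 undec-1-yne
Product: 7 (E)-1-iodoundec-1-ene, via alkenylzirconocene chloride 6 (not isolated)
Conditions: Cp2Zr(H)Cl (1.2 equiv), THF, rt; then I2, 0 °C
Reagents that add atoms: iodine, II
Why: Hydrozirconation with the Schwartz reagent is a syn, anti-Markovnikov addition that places zirconium on the terminal carbon, and iodinolysis of the C–Zr bond proceeds with retention, which fixes the E geometry.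

Step 4
Reactants: 7 (E)-1-iodoundec-1-ene; 8 5-chloropent-1-yne
Product: 9 (6E)-1-chlorohexadec-6-en-4-yne
Conditions: PdCl2(PPh3)2 (2 mol%), CuI (4 mol%), Et3N, THF, rt, degassed
Reagents that add atoms: none
Why: Sonogashira coupling: zerovalent palladium inserts into the vinyl C–I bond with retention of the E geometry and couples with the copper acetylide of 8, while the primary alkyl chloride does not undergo oxidative addition under these conditions.

Step 5
Reactants: 9 (6E)-1-chlorohexadec-6-en-4-yne; 4 3-[(2R)-oxetan-2-yl]propanal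
Product: 11 (9E)-1-[(2R)-oxetan-2-yl]nonadec-9-en-7-yn-3-ol (both carbinol epimers), via Grignard reagent 10 (not isolated)
Conditions: Mg turnings (BrCH2CH2Br-activated), THF, reflux; then 4, THF, −78 → 0 °C; aq NH4Cl
Reagents that add atoms: none
Why: Grignard addition: magnesium inserts into the primary C–Cl bond and the alkylmagnesium chloride adds 1,2 to the aldehyde, the oxetane and the internal enyne being inert to the reagent at low temperature; the new carbinol centre is formed without control and is erased in step 6.

Step 6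
Reactants: 11 (9E)-1-[(2R)-oxetan-2-yl]nonadec-9-en-7-yn-3-ol
Product: 12 (9E)-1-[(2R)-oxetan-2-yl]nonadec-9-en-7-yn-3-one
Conditions: Dess–Martin periodinane, NaHCO3, CH2Cl2, 0 °C → rt
Reagents that add atoms: none
Why: Dess–Martin oxidation should convert the secondary alcohol to the ketone under buffered, near-neutral conditions that leave the oxetane and the enyne untouched and remove the uncontrolled carbinol centre.

Step 7
Reactants: 12 (9E)-1-[(2R)-oxetan-2-yl]nonadec-9-en-7-yn-3-one
Product: 13 (2R)-2-[(9E)-3,3-dimethoxynonadec-9-en-7-yn-1-yl]oxetane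
Conditions: HC(OMe)3, MeOH, PPTS (10 mol%), rt; Et3N quench before concentration
Reagents that add atoms: methanol, CO; trimethyl orthoformate, COC(OC)OC
Why: Acid-catalysed ketalisation driven by the orthoformate as water scavenger; pyridinium tosylate is too weak an acid to protonate and open the 2-alkyloxetane, and the amine quench prevents ring opening on concentration.

Step 8
Reactants: 13 (2R)-2-[(9E)-3,3-dimethoxynonadec-9-en-7-yn-1-yl]oxetane; 14 hydrogen peroxide
Product: 16 2-[(3R,6S)-3-[(E)-hexadec-6-en-4-yn-1-yl]-3-methoxy-1,2-dioxan-6-yl]ethan-1-ol, via hydroperoxy ketal 15 (not isolated)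
Conditions: H2O2 (anhydrous, in Et2O, 5 equiv), CSA (10 mol%), Et2O, 0 °C; aq NaHCO3 wash, solvent swap to CH2Cl2; then TMSOTf (20 mol%), CH2Cl2, −78 → −20 °C; Et3N, aq NaHCO3
Reagents that add atoms: none
Why: Camphorsulfonic acid ionises the dimethyl ketal to an oxocarbenium ion that H2O2 captures (C3–O2, giving 15); TMSOTf then silylates the oxetane oxygen and the terminal hydroperoxide oxygen displaces it at C6 (O1–C6), which releases the C8 oxygen as the primary alcohol after work-up. The closest known reaction types are the acid-catalysed perhydrolysis of ketals and the Lewis-acid-promoted opening of oxetanes by hydroperoxides, used here in its intramolecular form. The 1,2-dioxane closes in the 6-exo-tet mode, since the breaking C6–O bond lies outside the forming ring, and relief of four-ring strain makes the closure irreversible. C6 is controlled by backside SN2 attack, which inverts the (R)-oxetane carbon to (6S); C3 is under thermodynamic control, because its remaining methoxy group ionises reversibly to a cyclic peroxycarbenium ion and settles axial (anomeric effect) on the chair that keeps the C6 arm equatorial, which is the cis, (3R) arrangement. The step needs opening at C6 and not at C8, which the tether secures because attack at C8 would pass through an eight-membered transition state, and it needs the internal hydroperoxide to win over free H2O2 and over the neighbouring methoxy oxygen, which is secured by washing out excess H2O2 before the Lewis acid is added and by the higher nucleophilicity of the peroxide oxygen.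

Step 9
Reactants: 16 2-[(3R,6S)-3-[(E)-hexadec-6-en-4-yn-1-yl]-3-methoxy-1,2-dioxan-6-yl]ethan-1-ol
Product: 18 2-[(3R,6S)-3-[(E)-hexadec-6-en-4-yn-1-yl]-3-methoxy-1,2-dioxan-6-yl]acetic acid, via dioxanylacetaldehyde 17 (not isolated)
Conditions: TEMPO (20 mol%), PhI(OAc)2 (2.2 equiv), MeCN/pH 7 phosphate buffer (1:1), 0 °C → rt
Reagents that add atoms: water, O
Why: Oxoammonium (TEMPO) oxidation with PhI(OAc)2 as terminal oxidant should take the primary alcohol through the aldehyde hydrate to the acid at neutral pH, conditions under which the dialkyl peroxide, the peroxyketal and the enyne are not oxidised and neither stereocentre can epimerise.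

Compound list
1 | (R)-1,2-epoxy-5-hexene, (2R)-2-(but-3-en-1-yl)oxirane | C=CCC[C@@H]1CO1 | starting material
2 | (2R)-2-(but-3-en-1-yl)oxetane | C=CCC[C@@H]1CCO1 | intermediate
3 | 3-{2-[(2R)-oxetan-2-yl]ethyl}-1,2,4-trioxolane (secondary ozonide, both epimers at the trioxolane carbon) | C1OC(CC[C@@H]2CCO2)OO1 | intermediate
4 | 3-[(2R)-oxetan-2-yl]propanal | O=CCC[C@@H]1CCO1 | intermediate
5 | undec-1-yne | CCCCCCCCCC#C | starting material
6 | chlorobis(cyclopentadienyl)[(1E)-undec-1-en-1-yl]zirconium, Cp2Zr(Cl)(CH=CH–C9H19) | CCCCCCCCC/C=C/[Zr+2]Cl.[cH-]1cccc1.[cH-]1cccc1 | intermediate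
7 | (E)-1-iodoundec-1-ene | CCCCCCCCC/C=C/I | intermediate
8 | 5-chloropent-1-yne | ClCCCC#C | starting material
9 | (6E)-1-chlorohexadec-6-en-4-yne | CCCCCCCCC/C=C/C#CCCCCl | intermediate
10 | (6E)-hexadec-6-en-4-yn-1-ylmagnesium chloride | CCCCCCCCC/C=C/C#CCCC[Mg]Cl | intermediate
11 | (9E)-1-[(2R)-oxetan-2-yl]nonadec-9-en-7-yn-3-ol (both epimers at C3 of the chain) | CCCCCCCCC/C=C/C#CCCCC(O)CC[C@@H]1CCO1 | intermediate
12 | (9E)-1-[(2R)-oxetan-2-yl]nonadec-9-en-7-yn-3-one | CCCCCCCCC/C=C/C#CCCCC(=O)CC[C@@H]1CCO1 | intermediate
13 | (2R)-2-[(9E)-3,3-dimethoxynonadec-9-en-7-yn-1-yl]oxetane | CCCCCCCCC/C=C/C#CCCCC(OC)(OC)CC[C@@H]1CCO1 | intermediate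
14 | hydrogen peroxide | OO | starting material
15 | (2R)-2-[(9E)-3-hydroperoxy-3-methoxynonadec-9-en-7-yn-1-yl]oxetane (both epimers at the peroxyketal carbon) | CCCCCCCCC/C=C/C#CCCCC(OC)(OO)CC[C@@H]1CCO1 | intermediate
16 | 2-[(3R,6S)-3-[(E)-hexadec-6-en-4-yn-1-yl]-3-methoxy-1,2-dioxan-6-yl]ethan-1-ol | CCCCCCCCC/C=C/C#CCCC[C@]1(OC)CC[C@@H](CCO)OO1 | intermediate
17 | 2-[(3R,6S)-3-[(E)-hexadec-6-en-4-yn-1-yl]-3-methoxy-1,2-dioxan-6-yl]acetaldehyde | CCCCCCCCC/C=C/C#CCCC[C@]1(OC)CC[C@@H](CC=O)OO1 | intermediate
18 | 2-[(3R,6S)-3-[(E)-hexadec-6-en-4-yn-1-yl]-3-methoxy-1,2-dioxan-6-yl]acetic acid | CCCCCCCCC/C=C/C#CCCC[C@]1(OC)CC[C@@H](CC(=O)O)OO1 | target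

Total steps: 9.
Longest linear sequence: 7 steps (steps 1, 2, 5, 6, 7, 8, 9 from 1; the side-chain branch through steps 3, 4, 5, 6, 7, 8, 9 is equally long).

Steps most likely to fail

1. Step 8. The acid stage may over-exchange (both methoxy groups replaced, or peroxide-bridged dimers), the hydroperoxy ketal may ionise and lose its peroxide before the ring closes, and the acid may attack the enyne. The fallback makes the methoxy hydroperoxide by trapping a carbonyl oxide with methanol instead of by acid exchange, and attaches the acid-sensitive enyne only after the ring is closed. The closure itself remains an oxetane opening, so this fallback does not cover a failure of that event as such.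

   It sets out from aldehyde 4. The Grignard reagent made from (5-chloropent-1-yn-1-yl)trimethylsilane and Mg in THF should add at −78 °C to give 1-[(2R)-oxetan-2-yl]-8-(trimethylsilyl)oct-7-yn-3-ol F1. Dess–Martin oxidation should give 1-[(2R)-oxetan-2-yl]-8-(trimethylsilyl)oct-7-yn-3-one F2, and Wittig methylenation (Ph3P=CH2, THF) the 1,1-disubstituted alkene (2R)-2-[3-methylidene-8-(trimethylsilyl)oct-7-yn-1-yl]oxetane F3. Ozonolysis in MeOH/CH2Cl2 at −78 °C, stopped once the alkene is consumed (the silylalkyne reacts far more slowly), should give (2R)-2-[3-hydroperoxy-3-methoxy-8-(trimethylsilyl)oct-7-yn-1-yl]oxetane F4. Catalytic TMSOTf in CH2Cl2 at low temperature should then close F4 to 2-[(3R,6S)-3-methoxy-3-[5-(trimethylsilyl)pent-4-yn-1-yl]-1,2-dioxan-6-yl]ethan-1-ol F5, with the same inversion at C6 and equilibration at C3. Buffered fluoride (Bu4NF/AcOH, THF, 0 °C) should free the alkyne as 2-[(3R,6S)-3-methoxy-3-(pent-4-yn-1-yl)-1,2-dioxan-6-yl]ethan-1-ol F6. Sonogashira coupling of F6 with vinyl iodide 7 (PdCl2(PPh3)2, CuI, Et3N, THF, rt) comes back to the route at 16.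

2. Step 5. Magnesium insertion into the unactivated primary chloride may be slow, prolonged reflux may cause Wurtz-type homocoupling, and the basic reagent may enolise the small aldehyde instead of adding. The fallback generates the carbanion by halogen–lithium exchange at low temperature instead of by metal insertion. It sets out from chloride 9: Finkelstein exchange (NaI, acetone, reflux) should give (6E)-1-iodohexadec-6-en-4-yne F7, and t-BuLi (2 equiv, Et2O/pentane, −78 °C) should convert it within minutes to (6E)-hexadec-6-en-4-yn-1-yllithium F8. Addition of F8 to aldehyde 4 at −78 °C comes back to the route at 11.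

3. Step 1. The ring expansion needs a long reaction at raised temperature, conversion may stop early, and the small volatile product may be lost on separation from the solvent. The fallback builds the oxetane by the classical ring closure of a 1,3-diol monosulfonate. It sets out from epoxide 1: opening at the CH2 terminus with (i-PrO)Me2SiCH2MgCl and CuI (10 mol%) in THF at −20 °C should give (3R)-1-[dimethyl(propan-2-yloxy)silyl]hept-6-en-3-ol F9. Tamao–Fleming oxidation (H2O2, KF, KHCO3, THF/MeOH) should give (3R)-hept-6-ene-1,3-diol F10, and selective sulfonylation of the primary hydroxyl (TsCl, Et3N, Bu2SnO cat., CH2Cl2, 0 °C) should give (3R)-3-hydroxyhept-6-en-1-yl 4-methylbenzenesulfonate F11. Treatment with KOtBu in THF closes the ring by attack of the secondary alkoxide on the primary sulfonate, which leaves the stereocentre untouched and comes back to the route at 2.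

Further compounds
F1 | step 8 | 1-[(2R)-oxetan-2-yl]-8-(trimethylsilyl)oct-7-yn-3-ol (both carbinol epimers) | C[Si](C)(C)C#CCCCC(O)CC[C@@H]1CCO1
F2 | step 8 | 1-[(2R)-oxetan-2-yl]-8-(trimethylsilyl)oct-7-yn-3-one | C[Si](C)(C)C#CCCCC(=O)CC[C@@H]1CCO1
F3 | step 8 | (2R)-2-[3-methylidene-8-(trimethylsilyl)oct-7-yn-1-yl]oxetane | C[Si](C)(C)C#CCCCC(=C)CC[C@@H]1CCO1
F4 | step 8 | (2R)-2-[3-hydroperoxy-3-methoxy-8-(trimethylsilyl)oct-7-yn-1-yl]oxetane (both epimers at the peroxyketal carbon) | C[Si](C)(C)C#CCCCC(OC)(OO)CC[C@@H]1CCO1
F5 | step 8 | 2-[(3R,6S)-3-methoxy-3-[5-(trimethylsilyl)pent-4-yn-1-yl]-1,2-dioxan-6-yl]ethan-1-ol | C[Si](C)(C)C#CCCC[C@]1(OC)CC[C@@H](CCO)OO1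
F6 | step 8 | 2-[(3R,6S)-3-methoxy-3-(pent-4-yn-1-yl)-1,2-dioxan-6-yl]ethan-1-ol | C#CCCC[C@]1(OC)CC[C@@H](CCO)OO1
F7 | step 5 | (6E)-1-iodohexadec-6-en-4-yne | CCCCCCCCC/C=C/C#CCCCI
F8 | step 5 | (6E)-hexadec-6-en-4-yn-1-yllithium | CCCCCCCCC/C=C/C#CCCC[Li]
F9 | step 1 | (3R)-1-[dimethyl(propan-2-yloxy)silyl]hept-6-en-3-ol | C=CCC[C@@H](O)CC[Si](C)(C)OC(C)C
F10 | step 1 | (3R)-hept-6-ene-1,3-diol | C=CCC[C@@H](O)CCO
F11 | step 1 | (3R)-3-hydroxyhept-6-en-1-yl 4-methylbenzenesulfonate | C=CCC[C@@H](O)CCOS(=O)(=O)c1ccc(C)cc1
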